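**Strategy.** Germacrane numbering is used (lactone O on C6, tiglate on C8, OH on C1, acetate on C3, C15H2OH on C4). The route rests on disconnecting the C3–C4 bond of the cyclodecadiene: an intramolecular Nozaki–Hiyama–Kishi reaction closes the ten-membered carbocycle last, exploiting the allylic carbinol C3 beside the Z-trisubstituted C4=C5 alkene, and in one operation forms the ring and the C3 stereocentre with retention of alkene geometry. The precursor is a seco-aldehyde whose trans α-methylene-γ-butyrolactone is already closed; it carries a (Z)-alkenyl iodide (C4) on C6 and, on C7, the C8 tiglate, the Z C9=C10 alkene, the silylated C1 carbinol and the C3 aldehyde. Both Z alkenes come from stereospecific alkyne additions.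

Key step: step 15

Remark: TBSO = tert-butyldimethylsilyloxy, PMBO = 4-methoxybenzyloxy; locants C1–C15 are germacrane numbers.
Remark: the chromium Barbier reaction of step 11 is assumed to follow the usual chair transition state (anti simple diastereoselection, 8α alcohol); this is why the tiglate is introduced with inversion in step 12.

Step 1
Reactants: 1 3-[(4-methoxybenzyl)oxy]propan-1-ol
Product: 2 3-[(4-methoxybenzyl)oxy]propanal
Conditions: TEMPO (10 mol%), PhI(OAc)2, CH2Cl2, rt
Reagents that add atoms: none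
Why: Oxoammonium (TEMPO/BAIB) oxidation should stop at the aldehyde and leave the PMB ether untouched.

Step 2
Reactants: 2 3-[(4-methoxybenzyl)oxy]propanal; 3 methyl propiolate
Product: 5 methyl (S)-4-hydroxy-6-[(4-methoxybenzyl)oxy]hex-2-ynoate, via methylzinc acetylide 4 (not isolated)
Conditions: Me2Zn, ProPhenol (20 mol%; antipode that delivers the S alcohol), Ph3PO (40 mol%), toluene, 4 °C
Reagents that add atoms: none
Why: Zinc–ProPhenol catalysed asymmetric alkynylation (Trost) adds the alkynylzinc to one aldehyde face and sets the future C1 carbinol under ligand control.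

Step 3
Reactants: 5 methyl (S)-4-hydroxy-6-[(4-methoxybenzyl)oxy]hex-2-ynoate
Product: 6 methyl (S)-4-(TBSO)-6-(PMBO)hex-2-ynoate
Conditions: TBSOTf, 2,6-lutidine, CH2Cl2, −78 → 0 °C
Reagents that add atoms: tert-butyldimethylsilyl triflate, CC(C)(C)[Si](C)(C)OS(=O)(=O)C(F)(F)F
Why: Standard silylation of a propargylic alcohol; the TBS ether is carried to the last step.

Step 4
Reactants: 6 methyl (S)-4-(TBSO)-6-(PMBO)hex-2-ynoate
Product: 8 methyl (S,Z)-4-(TBSO)-6-(PMBO)-3-methylhex-2-enoate, via alkenylcuprate 7 (not isolated)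
Conditions: Me2CuLi (from MeLi, CuI), THF, −78 °C; MeOH then aq NH4Cl at −78 °C
Reagents that add atoms: lithium dimethylcuprate, [Li+].C[Cu-]C
Why: syn-Carbocupration of the ynoate puts the C14 methyl on C10 and copper on C9 on the same side, and cold protonation with retention should give the Z enoate (C1 and C8 cis), fixing the C9=C10 geometry.

Step 5
Reactants: 8 methyl (S,Z)-4-(TBSO)-6-(PMBO)-3-methylhex-2-enoate
Product: 9 (S,Z)-4-(TBSO)-6-(PMBO)-3-methylhex-2-en-1-ol
Conditions: DIBAL-H, CH2Cl2, −78 °C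
Reagents that add atoms: none
Why: 1,2-Reduction of the enoate to the allylic alcohol does not touch the alkene geometry or the silyl and PMB ethers.

Step 6
Reactants: 9 (S,Z)-4-(TBSO)-6-(PMBO)-3-methylhex-2-en-1-ol
Product: 10 (S,Z)-4-(TBSO)-6-(PMBO)-3-methylhex-2-enal
Conditions: MnO2, CH2Cl2, rt
Reagents that add atoms: none
Why: Neutral allylic oxidation with MnO2 should deliver the Z enal without isomerisation; it is used at once.

Step 7
Reactants: 11 acrolein; 12 tert-butyldimethyl(prop-2-yn-1-yloxy)silane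
Product: 14 (S)-6-(TBSO)hex-1-en-4-yn-3-ol, via methylzinc acetylide 13 (not isolated)
Conditions: Me2Zn, ProPhenol (20 mol%; same antipode as in step 2), Ph3PO (40 mol%), toluene, 4 °C
Reagents that add atoms: none
Why: The same Trost alkynylation, for which α,β-unsaturated aldehydes are the preferred substrate class, gives 1,2-addition and sets the future C6 carbinol under ligand control.

Step 8
Reactants: 14 (S)-6-(TBSO)hex-1-en-4-yn-3-ol
Product: 16 (3S,4Z)-6-(TBSO)-5-iodohexa-1,4-dien-3-ol, via cyclic alkenylalanate 15 (not isolated)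
Conditions: Red-Al, THF, 0 °C; then I2, −78 °C
Reagents that add atoms: iodine, II
Why: Alkoxide-directed trans-hydroalumination delivers hydride to the proximal alkyne carbon (C5) and aluminium to the distal one (C4), and iodinolysis with retention gives the Z alkenyl iodide (C15 trans to C6); low temperature suppresses β-elimination of silyloxide.

Step 9
Reactants: 16 (3S,4Z)-6-(TBSO)-5-iodohexa-1,4-dien-3-ol; 17 2-(bromomethyl)acrylic acid
Product: 18 (3S,4Z)-6-(TBSO)-5-iodohexa-1,4-dien-3-yl 2-(bromomethyl)acrylate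
Conditions: DIC, DMAP (5 mol%), CH2Cl2, −10 → 0 °C
Reagents that add atoms: none
Why: Carbodiimide (Steglich) esterification at low temperature acylates the secondary alcohol without displacing the allylic bromide; C6 is not touched.

Step 10
Reactants: 18 (3S,4Z)-6-(TBSO)-5-iodohexa-1,4-dien-3-yl 2-(bromomethyl)acrylate
Product: 19 (S)-3-(bromomethyl)-5-[(Z)-3-(TBSO)-2-iodoprop-1-en-1-yl]furan-2(5H)-one
Conditions: Grubbs II (5 mol%), CH2Cl2, 40 °C, 5 mM
Reagents that add atoms: none
Why: Ring-closing metathesis between the terminal vinyl group and the acrylate closes the butenolide with loss of ethylene; the hindered trisubstituted alkenyl iodide is inert to the catalyst.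

Step 11
Reactants: 19 (S)-3-(bromomethyl)-5-[(Z)-3-(TBSO)-2-iodoprop-1-en-1-yl]furan-2(5H)-one; 10 (S,Z)-4-(TBSO)-6-(PMBO)-3-methylhex-2-enal
Product: 21 (4R,5S)-4-[(1S,2Z,4S)-4-(TBSO)-1-hydroxy-6-(PMBO)-3-methylhex-2-en-1-yl]-5-[(Z)-3-(TBSO)-2-iodoprop-1-en-1-yl]-3-methylenedihydrofuran-2(3H)-one, via allylchromium dichloride 20 (not isolated)
Conditions: CrCl2 (nickel-free, 3 equiv), THF, rt
Reagents that add atoms: none
Why: Chromium Barbier allylation with a 3-(bromomethyl)butenolide: the allylchromium adds through C7 in a chair Zimmerman–Traxler transition state, anti to the C6 substituent (trans lactone) and with the ring-locked E allyl geometry giving the anti adduct (8α-OH, 8S), while unveiling the exocyclic C11=C13 methylene; without nickel the alkenyl iodide is not activated.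

Step 12
Reactants: 21 the 8α-alcohol from step 11; 22 tiglic acid
Product: 23 (4R,5S)-4-[(1R,2Z,4S)-4-(TBSO)-6-(PMBO)-3-methyl-1-(tigloyloxy)hex-2-en-1-yl]-5-[(Z)-3-(TBSO)-2-iodoprop-1-en-1-yl]-3-methylenedihydrofuran-2(3H)-one
Conditions: PPh3, DIAD, toluene, 0 °C → rt
Reagents that add atoms: none
Why: Mitsunobu esterification displaces the allylic oxyphosphonium by tiglate in an SN2 step, inverting C8 to the required 8β (8R) configuration and installing the tiglate in the same operation.

Step 13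
Reactants: 23 the C8 tiglate PMB ether
Product: 24 (4R,5S)-4-[(1R,2Z,4S)-4-(TBSO)-6-hydroxy-3-methyl-1-(tigloyloxy)hex-2-en-1-yl]-5-[(Z)-3-(TBSO)-2-iodoprop-1-en-1-yl]-3-methylenedihydrofuran-2(3H)-one
Conditions: DDQ, CH2Cl2/pH 7 buffer, 0 °C
Reagents that add atoms: none
Why: Oxidative PMB cleavage is orthogonal to the silyl ethers, both esters, the alkenyl iodide and the α-methylene lactone.

Step 14
Reactants: 24 the C3 primary alcohol
Product: 25 (4R,5S)-4-[(1R,2Z,4S)-4-(TBSO)-3-methyl-6-oxo-1-(tigloyloxy)hex-2-en-1-yl]-5-[(Z)-3-(TBSO)-2-iodoprop-1-en-1-yl]-3-methylenedihydrofuran-2(3H)-one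
Conditions: Dess–Martin periodinane, NaHCO3, CH2Cl2, 0 °C → rt
Reagents that add atoms: none
Why: Buffered Dess–Martin oxidation gives the β-silyloxy aldehyde without β-elimination or epimerisation; it is used directly.

Step 15
Reactants: 25 the seco-aldehyde alkenyl iodide
Product: 27 (1S,3S,6R,7R,8R)-1,15-bis(TBSO)-3-hydroxy-8-(tigloyloxy)germacra-4Z,9Z,11(13)-trien-12,6-olide, via alkenylchromium dichloride 26 (not isolated)
Conditions: CrCl2 (10 equiv), NiCl2 (1 mol% of Cr), DMSO–THF, rt, 2 mM, syringe-pump addition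
Reagents that add atoms: none
Why: Ni(0) inserts into the C4–I bond and transmetalates to Cr(III), giving alkenylchromium 26 with retention of the Z geometry, which adds intramolecularly to the C3 aldehyde (Nozaki–Hiyama–Kishi reaction; the closest known type is the NHK macrocyclisation that closes ten-membered germacranolide carbocycles onto a preformed α-methylene lactone). The ten-membered ring is closed by C3–C4 bond formation in a 10-exo-trig addition of the alkenyl metal to the carbonyl, whose oxygen ends outside the ring as the C3 hydroxyl. The only new stereocentre, C3, is set by the macrocyclic transition state: the two Z alkenes (A1,3 strain at C6 and C1) and the trans lactone preorganise the chain, so that the aldehyde should be attacked with its oxygen on the ring periphery and anti to the C1–OTBS dipole, giving the 1,3-anti (3S) alcohol. The step needs chemoselectivity for the alkenyl iodide and the aldehyde over the two enoate acceptors and the allylic esters, which the non-basic, aldehyde-selective organochromium(III) secures, and cyclisation over oligomerisation, which high dilution and slow addition secure.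

Step 16
Reactants: 27 the macrocyclic C3 alcohol
Product: 28 (1S,3S,6R,7R,8R)-3-acetoxy-1,15-bis(TBSO)-8-(tigloyloxy)germacra-4Z,9Z,11(13)-trien-12,6-olide
Conditions: Ac2O, DMAP, pyridine, CH2Cl2, 0 °C
Reagents that add atoms: acetic anhydride, CC(=O)OC(C)=O
Why: The C3 hydroxyl is the only free alcohol, so standard acetylation should be selective by default.

Step 17
Reactants: 28 the bis-silyl ether acetate
Product: 29 target
Conditions: HF·pyridine, pyridine, THF, 0 °C → rt
Reagents that add atoms: none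
Why: Buffered HF·pyridine removes both TBS ethers (C1 and C15) under mildly acidic conditions that should avoid acetyl migration and spare the esters and the α-methylene lactone.

**Compound list**

1 | 3-[(4-methoxybenzyl)oxy]propan-1-ol | COc1ccc(COCCCO)cc1 | starting material
2 | 3-[(4-methoxybenzyl)oxy]propanal | COc1ccc(COCCC=O)cc1 | intermediate
3 | methyl propiolate | C#CC(=O)OC | starting material
4 | methyl 3-(methylzincio)prop-2-ynoate (methylzinc acetylide) | C[Zn]C#CC(=O)OC | intermediate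
5 | methyl (S)-4-hydroxy-6-[(4-methoxybenzyl)oxy]hex-2-ynoate | COc1ccc(COCC[C@H](O)C#CC(=O)OC)cc1 | intermediate
6 | methyl (S)-4-(TBSO)-6-(PMBO)hex-2-ynoate | COc1ccc(COCC[C@H](O[Si](C)(C)C(C)(C)C)C#CC(=O)OC)cc1 | intermediate
7 | lithium methyl(alkenyl)cuprate from syn-addition to 6 (Cu on C9, cis to the new methyl) | COc1ccc(COCC[C@H](O[Si](C)(C)C(C)(C)C)/C(C)=C(/[Cu-]C)C(=O)OC)cc1.[Li+] | intermediate
8 | methyl (S,Z)-4-(TBSO)-6-(PMBO)-3-methylhex-2-enoate | COc1ccc(COCC[C@H](O[Si](C)(C)C(C)(C)C)/C(C)=C\C(=O)OC)cc1 | intermediate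
9 | (S,Z)-4-(TBSO)-6-(PMBO)-3-methylhex-2-en-1-ol | COc1ccc(COCC[C@H](O[Si](C)(C)C(C)(C)C)/C(C)=C\CO)cc1 | intermediate
10 | (S,Z)-4-(TBSO)-6-(PMBO)-3-methylhex-2-enal | COc1ccc(COCC[C@H](O[Si](C)(C)C(C)(C)C)/C(C)=C\C=O)cc1 | intermediate
11 | acrolein | C=CC=O | starting material
12 | tert-butyldimethyl(prop-2-yn-1-yloxy)silane | C#CCO[Si](C)(C)C(C)(C)C | starting material
13 | methyl[3-(TBSO)prop-1-yn-1-yl]zinc (methylzinc acetylide) | C[Zn]C#CCO[Si](C)(C)C(C)(C)C | intermediate
14 | (S)-6-(TBSO)hex-1-en-4-yn-3-ol | O[C@@H](C=C)C#CCO[Si](C)(C)C(C)(C)C | intermediate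
15 | sodium 2,2-bis(2-methoxyethoxy)-2,5-dihydro-1,2-oxaaluminol-2-uide bearing 5-vinyl (S) and 3-CH2OTBS (cyclic alkenylalanate) | C=C[C@H]1C=C(CO[Si](C)(C)C(C)(C)C)[Al-](OCCOC)(OCCOC)O1.[Na+] | intermediate
16 | (3S,4Z)-6-(TBSO)-5-iodohexa-1,4-dien-3-ol | O[C@@H](C=C)/C=C(I)/CO[Si](C)(C)C(C)(C)C | intermediate
17 | 2-(bromomethyl)acrylic acid | C=C(CBr)C(=O)O | starting material
18 | (3S,4Z)-6-(TBSO)-5-iodohexa-1,4-dien-3-yl 2-(bromomethyl)acrylate | C=C(CBr)C(=O)O[C@@H](C=C)/C=C(I)/CO[Si](C)(C)C(C)(C)C | intermediate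
19 | (S)-3-(bromomethyl)-5-[(Z)-3-(TBSO)-2-iodoprop-1-en-1-yl]furan-2(5H)-one | O=C1O[C@@H](C=C1CBr)/C=C(I)/CO[Si](C)(C)C(C)(C)C | intermediate
20 | allylchromium(III) dichloride derived from 19 (Cr on C13) | O=C1O[C@@H](C=C1C[Cr](Cl)Cl)/C=C(I)/CO[Si](C)(C)C(C)(C)C | intermediate
21 | (4R,5S)-4-[(1S,2Z,4S)-4-(TBSO)-1-hydroxy-6-(PMBO)-3-methylhex-2-en-1-yl]-5-[(Z)-3-(TBSO)-2-iodoprop-1-en-1-yl]-3-methylenedihydrofuran-2(3H)-one (trans lactone, 8α-OH) | C=C1C(=O)O[C@H](/C=C(I)/CO[Si](C)(C)C(C)(C)C)[C@H]1[C@@H](O)/C=C(C)\[C@@H](O[Si](C)(C)C(C)(C)C)CCOCc1ccc(OC)cc1 | intermediate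
22 | tiglic acid, (E)-2-methylbut-2-enoic acid | C/C=C(\C)C(=O)O | starting material
23 | (4R,5S)-4-[(1R,2Z,4S)-4-(TBSO)-6-(PMBO)-3-methyl-1-(tigloyloxy)hex-2-en-1-yl]-5-[(Z)-3-(TBSO)-2-iodoprop-1-en-1-yl]-3-methylenedihydrofuran-2(3H)-one (8β-OTig) | C=C1C(=O)O[C@H](/C=C(I)/CO[Si](C)(C)C(C)(C)C)[C@H]1[C@H](OC(=O)/C(C)=C/C)/C=C(C)\[C@@H](O[Si](C)(C)C(C)(C)C)CCOCc1ccc(OC)cc1 | intermediate
24 | (4R,5S)-4-[(1R,2Z,4S)-4-(TBSO)-6-hydroxy-3-methyl-1-(tigloyloxy)hex-2-en-1-yl]-5-[(Z)-3-(TBSO)-2-iodoprop-1-en-1-yl]-3-methylenedihydrofuran-2(3H)-one | C=C1C(=O)O[C@H](/C=C(I)/CO[Si](C)(C)C(C)(C)C)[C@H]1[C@H](OC(=O)/C(C)=C/C)/C=C(C)\[C@@H](O[Si](C)(C)C(C)(C)C)CCO | intermediate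
25 | (4R,5S)-4-[(1R,2Z,4S)-4-(TBSO)-3-methyl-6-oxo-1-(tigloyloxy)hex-2-en-1-yl]-5-[(Z)-3-(TBSO)-2-iodoprop-1-en-1-yl]-3-methylenedihydrofuran-2(3H)-one (seco-aldehyde) | C=C1C(=O)O[C@H](/C=C(I)/CO[Si](C)(C)C(C)(C)C)[C@H]1[C@H](OC(=O)/C(C)=C/C)/C=C(C)\[C@@H](O[Si](C)(C)C(C)(C)C)CC=O | intermediate
26 | alkenylchromium(III) dichloride derived from 25 (Cr on C4, Z geometry retained) | C=C1C(=O)O[C@H](/C=C([Cr](Cl)Cl)/CO[Si](C)(C)C(C)(C)C)[C@H]1[C@H](OC(=O)/C(C)=C/C)/C=C(C)\[C@@H](O[Si](C)(C)C(C)(C)C)CC=O | intermediate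
27 | (1S,3S,6R,7R,8R)-1,15-bis(TBSO)-3-hydroxy-8-(tigloyloxy)germacra-4Z,9Z,11(13)-trien-12,6-olide | C=C1C(=O)O[C@@H]2/C=C(/CO[Si](C)(C)C(C)(C)C)[C@@H](O)C[C@H](O[Si](C)(C)C(C)(C)C)/C(C)=C\[C@@H](OC(=O)/C(C)=C/C)[C@@H]12 | intermediate
28 | (1S,3S,6R,7R,8R)-3-acetoxy-1,15-bis(TBSO)-8-(tigloyloxy)germacra-4Z,9Z,11(13)-trien-12,6-olide | C=C1C(=O)O[C@@H]2/C=C(/CO[Si](C)(C)C(C)(C)C)[C@@H](OC(C)=O)C[C@H](O[Si](C)(C)C(C)(C)C)/C(C)=C\[C@@H](OC(=O)/C(C)=C/C)[C@@H]12 | intermediate
29 | target | C=C1C(=O)O[C@@H]2/C=C(/CO)[C@@H](OC(C)=O)C[C@H](O)/C(C)=C\[C@@H](OC(=O)/C(C)=C/C)[C@@H]12 | target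

**Step count.** Total: 17 steps. Longest linear sequence: 13 steps (steps 1–6, then 11–17); the bromolactone arm (steps 7–10) is convergent.

**Steps most likely to fail**

1. Step 15 (macrocyclisation). What may go wrong: poor or reversed facial selectivity in the addition to the C3 aldehyde, because the macrocyclic bias is predicted and not proven; oligomerisation may also compete. Fallback: the C3 configuration is set by reagent-controlled reduction and no longer by the ring closure. Setting out from 25, the cyclisation product containing the 3R epimer of 27 F1 is oxidised with Dess–Martin periodinane to the macrocyclic C3 enone F2. F2 is reduced with (R)-Me-CBS and catecholborane at −78 °C, the antipode that the usual model (alkenyl as the large group) predicts for the 3S alcohol, and the route is rejoined at 27.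

2. Step 12 (Mitsunobu inversion at C8). What may go wrong: no displacement at the hindered allylic carbinol, elimination towards a diene, or ionisation to an allyl cation with loss of stereospecificity or SN2′ transposition. Fallback: oxidation, reduction and retentive acylation in place of SN2 inversion. Setting out from 21, Dess–Martin oxidation gives the C8 enone F3. F3 is reduced under reagent control ((R)-Me-CBS, catecholborane, −78 °C, again with the alkenyl group taken as the large substituent) to the 8β alcohol F4. F4 is acylated with tiglic acid 22 under Yamaguchi conditions (2,4,6-trichlorobenzoyl chloride, Et3N, DMAP) and the route is rejoined at 23. F3 has an enolisable C7, so it would have to be handled cold and without base.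

3. Step 7 (asymmetric alkynylation of acrolein). What may go wrong: erosion of enantioselectivity by uncatalysed background addition, and polymerisation of acrolein. Fallback: resolution in place of asymmetric catalysis. Setting out from 12, deprotonation with n-BuLi (THF, −78 °C) and addition to acrolein 11 gives the racemic enynol F5. Lipase-catalysed acetylation (Amano PS or CAL-B, vinyl acetate) should convert the R enantiomer into the acetate F6 (Kazlauskas rule, alkynyl arm as the large group) and leave the S alcohol, which rejoins the route at 14.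

**Further compounds**

F1 | step 15 | (1S,3R,6R,7R,8R)-1,15-bis(TBSO)-3-hydroxy-8-(tigloyloxy)germacra-4Z,9Z,11(13)-trien-12,6-olide (3-epimer of 27) | C=C1C(=O)O[C@@H]2/C=C(/CO[Si](C)(C)C(C)(C)C)[C@H](O)C[C@H](O[Si](C)(C)C(C)(C)C)/C(C)=C\[C@@H](OC(=O)/C(C)=C/C)[C@@H]12
F2 | step 15 | (1S,6R,7R,8R)-1,15-bis(TBSO)-3-oxo-8-(tigloyloxy)germacra-4Z,9Z,11(13)-trien-12,6-olide (macrocyclic C3 enone) | C=C1C(=O)O[C@@H]2/C=C(/CO[Si](C)(C)C(C)(C)C)C(=O)C[C@H](O[Si](C)(C)C(C)(C)C)/C(C)=C\[C@@H](OC(=O)/C(C)=C/C)[C@@H]12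
F3 | step 12 | (4S,5S)-4-[(2Z,4S)-4-(TBSO)-6-(PMBO)-3-methylhex-2-enoyl]-5-[(Z)-3-(TBSO)-2-iodoprop-1-en-1-yl]-3-methylenedihydrofuran-2(3H)-one (C8 enone) | C=C1C(=O)O[C@H](/C=C(I)/CO[Si](C)(C)C(C)(C)C)[C@H]1C(=O)/C=C(C)\[C@@H](O[Si](C)(C)C(C)(C)C)CCOCc1ccc(OC)cc1
F4 | step 12 | (4R,5S)-4-[(1R,2Z,4S)-4-(TBSO)-1-hydroxy-6-(PMBO)-3-methylhex-2-en-1-yl]-5-[(Z)-3-(TBSO)-2-iodoprop-1-en-1-yl]-3-methylenedihydrofuran-2(3H)-one (8β alcohol, C8 epimer of 21) | C=C1C(=O)O[C@H](/C=C(I)/CO[Si](C)(C)C(C)(C)C)[C@H]1[C@H](O)/C=C(C)\[C@@H](O[Si](C)(C)C(C)(C)C)CCOCc1ccc(OC)cc1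
F5 | step 7 | racemic 6-(TBSO)hex-1-en-4-yn-3-ol | C=CC(O)C#CCO[Si](C)(C)C(C)(C)C
F6 | step 7 | (R)-6-(TBSO)hex-1-en-4-yn-3-yl acetate | CC(=O)O[C@H](C=C)C#CCO[Si](C)(C)C(C)(C)C
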